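Ash holds target plus side product at 49.0% after 2.00 h and 47.0% after 6.00 h while its target falls, so we take the end share of target as a clock for how long the product has stood.

| flask | substrate | partner | remark | time |
|---|---|---|---|---|
| ash | 26 mM | 104 mM | run made earlier |  |
| maple | 36 mM | 104 mM | run made earlier |  |
| birch | 57 mM | 104 mM | run made earlier |  |
| elm | 26 mM | 52 mM | run made earlier |  |
| south | 26 mM (in portions, 2, over 4.0 h) | 104 mM | first portion at the start, last at 4.0 h | 6.0 h |
| west | 26 mM | 104 mM | everything together at the start | 6.0 h |
| north-east | 26 mM (fed, over 4.0 h) | 104 mM | all else is in the flask from the start; the feed brings no volume worth counting | 6.0 h |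
| north | 26 mM | 104 mM (fed, over 4.0 h) | all else is in the flask from the start; the feed brings no volume worth counting | 6.0 h |

- ash (time / h: target / %, side product / %): 0.833: 34, 3; 2.00: 38, 11; 4.00: 32, 16; 6.00: 24, 23
- maple (time / h: target / %, side product / %): 0.833: 32, 5; 2.00: 37, 9; 4.00: 27, 14; 6.00: 25, 19
- birch (time / h: target / %, side product / %): 0.833: 28, 2; 2.00: 30, 6; 4.00: 24, 15; 6.00: 20, 20
- elm (time / h: target / %, side product / %): 0.500: 10, 1; 1.00: 15, 2; 2.50: 22, 8; 6.00: 18, 19

(each reading ± 1.5 percentage points)

- what was read earlier has a scatter of 1.5 percentage points, one standard deviation

1. the best flask by share of target in target plus side product; "all alike" if 1.5 percentage points covers them all (south / west / north-east / north / all alike)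
2. share of target in target plus side product at the end, south
3. share of target in target plus side product at the end, west
4. share of target in target plus side product at the end, north-east
5. share of target in target plus side product at the end, north

1. Ash target goes from 38% to 24% over those hours, so k = 0.115 /h: the ageing constant, the fractional loss of target per hour while the sum stands still, a reading with its scatter.

2. Let S, the selectivity, be target over target plus side product. We take product of age a to have S = exp(−k·a), so a = ln(1/S)/k.

3. Old extreme: substrate becomes product the instant it enters. West gets 50.2%. South averages its two portions to 64.8%. North-east, averaged over the feed, gets 63.7%.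

4. Young extreme: product is born at the last moment, with no age, and S = 100%.

5. We expect the flasks near the old extreme, since ash reads S = 51.1%. Birch ends with 22.8 mM of product against 12.2 mM in ash, so we let south's late portion convert.

6. Elm, with half the partner, reads an age of 6.27 h, no younger than ash. So we put north between west and north-east, and south first, ahead of north-east by 1.1 percentage points.

The forecast differs. It names north, with south 52%, west 51%, north-east 55% and north 66%, holding that “the late portion meets a dead system”.

The flask gives south: south 69.7%, west 54.3%, north-east 67.8%, north 59.3%.

    intermediate A → side product (k = 0.00380 /min)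
    substrate ⇌ dormant form (K = 2.00, k = 0.00370 /min)
    partner + intermediate B → target (k = 0.630 /M/min)
    target ⇌ isomer of the product (K = 2.50, k = 0.00540 /min)
    substrate + partner ⇌ intermediate B (K = 14.0 /M, k = 0.330 /M/min)
    substrate + partner → intermediate A (k = 0.100 /M/min)

South's target stands at 14.8% after 4.00 h, just before the last addition, and at 30.6% after 6.00 h. With k, south's share reads as an age of 3.14 h and north-east's as 3.39 h. North-east dosed over 0.400 h gives 55.3%, an age of 5.16 h, older by 1.77 h, while the midpoint of its dose moves by 1.80 h.

(The numbers in the tables come from a simulation for substances that don't exist; the scatter is artificial.)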